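**Plan**
- Retrosynthesis: the three O–benzyl bonds and the flavonol C3–O bond are cut last. Ring C is then opened at O1–C8a, C4–C4a and O1–C2, giving a ring-A aryne (from silyl triflate 8) and arylpropiolic acid 17. Acid 17 is cut at the aryl–alkyne bond (bromide 15 + propiolic acid), and the chroman at its pyran ring (4-bromophenol + a C5 propargylic chloride).
- Enabling feature: in ring A, O1 sits on C8a and the carbonyl carbon C4 on the adjacent C4a, with the C5 oxygen next to C4a. This vicinal O/acyl pair ortho to an alkoxy group is what a 3-alkoxybenzyne gives on insertion into a carboxyl C–O bond.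
- Forward order: the chroman pyran ring is made first (propargyl ether, Claisen/electrocyclisation), then the stereocentre, then the alkynoic acid. The aryne precursor is made in parallel in three steps. Ring C is closed in the convergent step, and C3 hydroxylation and global debenzylation finish the route.
- Stereochemistry: the only stereocentre, chroman C3 (R), comes from a Jacobsen–Katsuki epoxidation of chromene 12 with the (R,R)-salen manganese chloride complex. Hydride opening at C4 leaves the C3–O bond intact, and no later step can epimerise it.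

Key step: step 10

Remark: the catalyst hand in step 6 is chosen from the established sense of this epoxidation on 2,2-dimethylchromenes, where the (S,S)-complex gives the (3S,4S)-epoxide; the (R,R)-complex should therefore give (3R,4R).

**Step 1**
Reactants: 1 3,5-bis(benzyloxy)phenol
Product: 2 3,5-bis(benzyloxy)phenyl N-isopropylcarbamate
Conditions: iPrNCO, Et3N (cat.), CH2Cl2, rt
Reagents that add atoms: isopropyl isocyanate, CC(C)N=C=O
Why: Amine-catalysed addition of the phenol O–H to the isocyanate (carbamoylation) installs a strong ortho-directing group that can later be removed under mild amine conditions.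

**Step 2**
Reactants: 2 3,5-bis(benzyloxy)phenyl N-isopropylcarbamate
Product: 6 3,5-bis(benzyloxy)-2-(trimethylsilyl)phenyl N-isopropylcarbamate, via N-silyl carbamate 3 (not isolated), via aryllithium 4 (not isolated), via N-silyl arylsilane 5 (not isolated)
Conditions: TBSOTf, TMEDA, Et2O, 0 °C→rt; n-BuLi, TMEDA, −78 °C; TMSCl, −78 °C→rt; aq. NaHSO4 work-up
Reagents that add atoms: chlorotrimethylsilane, C[Si](C)(C)Cl
Why: Directed ortho-metalation, in which the in-situ N-silylated carbamate, the strongest director on the ring, acts together with the adjacent benzyloxy group to steer lithiation to C2 rather than to C4 between the two weaker benzyloxy directors, while −78 °C should hold back benzylic deprotonation and anionic Fries migration, and the N-silyl group is lost on aqueous work-up.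

**Step 3**
Reactants: 6 3,5-bis(benzyloxy)-2-(trimethylsilyl)phenyl N-isopropylcarbamate
Product: 8 3,5-bis(benzyloxy)-2-(trimethylsilyl)phenyl trifluoromethanesulfonate, via silyl phenol 7 (not isolated)
Conditions: Et2NH, DBU, MeCN, 40 °C; then PhNTf2, rt
Reagents that add atoms: N-phenylbis(trifluoromethanesulfonimide), O=S(=O)(N(c1ccccc1)S(=O)(=O)C(F)(F)F)C(F)(F)F
Why: One-pot carbamate cleavage and O-sulfonylation, in which the secondary carbamate loses isopropyl isocyanate by an E1cB pathway (trapped by Et2NH as a urea) and the phenoxide is triflated at once, so that the acid-sensitive, electron-rich silyl phenol need not be handled.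

**Step 4**
Reactants: 9 4-bromophenol; 10 3-chloro-3-methylbut-1-yne
Product: 11 1-bromo-4-[(2-methylbut-3-yn-2-yl)oxy]benzene
Conditions: DBU, CuCl2·2H2O (cat.), MeCN, 0 °C→rt
Reagents that add atoms: none
Why: Copper-catalysed propargylic substitution of the tertiary chloride by the phenoxide is the standard entry to aryl 1,1-dimethylpropargyl ethers and avoids a sluggish uncatalysed alkylation at a tertiary centre.

**Step 5**
Reactants: 11 1-bromo-4-[(2-methylbut-3-yn-2-yl)oxy]benzene
Product: 12 6-bromo-2,2-dimethyl-2H-chromene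
Conditions: PhNEt2, 190 °C
Reagents that add atoms: none
Why: Thermal aromatic propargyl Claisen rearrangement followed by enolisation, 1,5-hydrogen shift and oxa-6π electrocyclisation is the classical route to 2,2-dimethyl-2H-chromenes and leaves the para bromine untouched.

**Step 6**
Reactants: 12 6-bromo-2,2-dimethyl-2H-chromene
Product: 13 (3R,4R)-6-bromo-3,4-epoxy-2,2-dimethylchromane
Conditions: (R,R)-(salen)MnCl [chloro(R,R)-N,N'-bis(3,5-di-tert-butylsalicylidene)cyclohexane-1,2-diaminatomanganese, trivalent manganese] (4 mol%), aq. NaOCl (pH 11.3), 4-phenylpyridine N-oxide (cat.), CH2Cl2, 0 °C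
Reagents that add atoms: sodium hypochlorite, [Na+].[O-]Cl
Why: Jacobsen–Katsuki epoxidation, for which cis-configured 2,2-dimethylchromenes are among the best substrates, in which the oxo-manganese species carrying the (R,R)-ligand should deliver oxygen to one alkene face and so set C3 and C4 as (3R,4R).

**Step 7**
Reactants: 13 (3R,4R)-6-bromo-3,4-epoxy-2,2-dimethylchromane
Product: 14 (3R)-6-bromo-2,2-dimethylchroman-3-ol
Conditions: LiAlH4, THF, 0 °C
Reagents that add atoms: none
Why: SN2 hydride opening of the epoxide should occur at the benzylic C4, because C3 is neopentyl-like beside the quaternary C2, so the C3–O bond is never broken and the (3R) configuration is carried over, while the aryl bromide is inert to LiAlH4 at 0 °C.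

**Step 8**
Reactants: 14 (3R)-6-bromo-2,2-dimethylchroman-3-ol
Product: 15 (3R)-3-(benzyloxy)-6-bromo-2,2-dimethylchromane
Conditions: NaH, BnBr, n-Bu4NI (cat.), THF/DMF, 0 °C→rt
Reagents that add atoms: benzyl bromide, BrCc1ccccc1
Why: Williamson etherification, iodide-catalysed to overcome the hindrance next to the quaternary carbon, masks the one O–H that would otherwise add to the aryne and gives a group that is removed with the phenolic benzyl ethers at the end.

**Step 9**
Reactants: 15 (3R)-3-(benzyloxy)-6-bromo-2,2-dimethylchromane; 16 propiolic acid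
Product: 17 3-[(3R)-3-(benzyloxy)-2,2-dimethylchroman-6-yl]prop-2-ynoic acid
Conditions: PdCl2(PPh3)2 (5 mol%), dppb (10 mol%), DBU, DMSO, 50 °C; then cold aq. HCl
Reagents that add atoms: none
Why: Copper-free Sonogashira-type coupling of aryl bromides with propiolic acid as its DBU salt is an established route to arylpropiolic acids, and the low temperature and absence of copper should suppress decarboxylation and a second, decarboxylative coupling.

**Step 10**
Reactants: 8 3,5-bis(benzyloxy)-2-(trimethylsilyl)phenyl trifluoromethanesulfonate; 17 3-[(3R)-3-(benzyloxy)-2,2-dimethylchroman-6-yl]prop-2-ynoic acid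
Product: 20 5,7-bis(benzyloxy)-2-[(3R)-3-(benzyloxy)-2,2-dimethylchroman-6-yl]-4H-chromen-4-one, via aryne 18 (not isolated), via hydroxyaryl ynone 19 (not isolated)
Conditions: CsF (4 equiv), THF, 125 °C, sealed tube; 8 in 1.5-fold excess
Reagents that add atoms: none
Why: Fluoride strips the silyl group of 8 and triflate leaves to give aryne 18; the cesium carboxylate of 17 adds through oxygen to the aryne carbon meta to the flanking benzyloxy group (future C8a), and the aryl anion thus placed ortho to that benzyloxy group (future C4a) attacks the neighbouring ester carbonyl, the strained adduct opening to the phenoxide of ynone 19, so that O1–C8a and C4–C4a arise by net insertion of the aryne into the carboxyl C–O bond. The phenoxide oxygen then adds to the alkyne carbon beta to the ketone (O1–C2) in a 6-endo-dig oxa-Michael closure that forms ring C, the pyranone, and protonation at C3 gives 20. The closest known reaction type is the CsF-mediated insertion of arynes into the C–O bond of carboxylic acids to give ortho-hydroxyaryl ketones, which is known to run on to chromanones and chromones when the acid is unsaturated; here it is applied to a more heavily oxygenated aryne and a more elaborate arylpropiolic acid. No stereocentre is created, and the (3R) centre of the chroman is remote and carries no acidic hydrogen. Two selectivities are needed: the regiochemistry of the aryne addition, secured by the benzyloxy group beside the triple bond, which distorts the aryne so that nucleophiles attack the distal carbon (the second benzyloxy group, para to C4a, exerts only a weak opposing pull), and 6-endo over 5-exo (aurone) closure, favoured for a cesium phenoxide in aprotic THF at high temperature because the endo product is the more stable one and the exo addition is reversible.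

**Step 11**
Reactants: 20 5,7-bis(benzyloxy)-2-[(3R)-3-(benzyloxy)-2,2-dimethylchroman-6-yl]-4H-chromen-4-one
Product: 23 5,7-bis(benzyloxy)-2-[(3R)-3-(benzyloxy)-2,2-dimethylchroman-6-yl]-3-hydroxy-4H-chromen-4-one, via 3-lithioflavone 21 (not isolated), via C3 dimethyl boronate 22 (not isolated)
Conditions: LiN(iPr)2, THF, −78 °C; B(OMe)3, −78→0 °C; then AcOH, 30% aq. H2O2, 0 °C→rt
Reagents that add atoms: hydrogen peroxide, OO
Why: Carbonyl-directed lithiation of the flavone at C3, borylation and oxidative conversion of C–B into C–O is a known flavone-to-flavonol sequence, and the amide base at −78 °C is not strong enough to deprotonate the benzylic positions.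

**Step 12**
Reactants: 23 5,7-bis(benzyloxy)-2-[(3R)-3-(benzyloxy)-2,2-dimethylchroman-6-yl]-3-hydroxy-4H-chromen-4-one
Product: 24 3,5,7-trihydroxy-2-[(3R)-3-hydroxy-2,2-dimethylchroman-6-yl]-4H-chromen-4-one (CNP0411714.1)
Conditions: H2 (1 atm), Pd(OH)2/C, THF/MeOH, rt
Reagents that add atoms: none
Why: Catalytic hydrogenolysis should cleave the two aryl benzyl ethers and the alkyl benzyl ether in one operation, the flavonol C2=C3 bond and the non-benzylic chroman C–O bonds being inert under these conditions and the stereocentre untouched.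

**Compound list**
1 | 3,5-bis(benzyloxy)phenol | Oc1cc(OCc2ccccc2)cc(OCc2ccccc2)c1 | starting material
2 | 3,5-bis(benzyloxy)phenyl N-isopropylcarbamate | CC(C)NC(=O)Oc1cc(OCc2ccccc2)cc(OCc2ccccc2)c1 | intermediate
3 | 3,5-bis(benzyloxy)phenyl N-(tert-butyldimethylsilyl)-N-isopropylcarbamate (in flask) | CC(C)N(C(=O)Oc1cc(OCc2ccccc2)cc(OCc2ccccc2)c1)[Si](C)(C)C(C)(C)C | intermediate
4 | 3,5-bis(benzyloxy)-2-lithiophenyl N-(tert-butyldimethylsilyl)-N-isopropylcarbamate (in flask) | CC(C)N(C(=O)Oc1cc(OCc2ccccc2)cc(OCc2ccccc2)c1[Li])[Si](C)(C)C(C)(C)C | intermediate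
5 | 3,5-bis(benzyloxy)-2-(trimethylsilyl)phenyl N-(tert-butyldimethylsilyl)-N-isopropylcarbamate (in flask) | CC(C)N(C(=O)Oc1cc(OCc2ccccc2)cc(OCc2ccccc2)c1[Si](C)(C)C)[Si](C)(C)C(C)(C)C | intermediate
6 | 3,5-bis(benzyloxy)-2-(trimethylsilyl)phenyl N-isopropylcarbamate | CC(C)NC(=O)Oc1cc(OCc2ccccc2)cc(OCc2ccccc2)c1[Si](C)(C)C | intermediate
7 | 3,5-bis(benzyloxy)-2-(trimethylsilyl)phenol (in flask) | C[Si](C)(C)c1c(O)cc(OCc2ccccc2)cc1OCc1ccccc1 | intermediate
8 | 3,5-bis(benzyloxy)-2-(trimethylsilyl)phenyl trifluoromethanesulfonate | C[Si](C)(C)c1c(OCc2ccccc2)cc(OCc2ccccc2)cc1OS(=O)(=O)C(F)(F)F | intermediate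
9 | 4-bromophenol | Oc1ccc(Br)cc1 | starting material
10 | 3-chloro-3-methylbut-1-yne | C#CC(C)(C)Cl | starting material
11 | 1-bromo-4-[(2-methylbut-3-yn-2-yl)oxy]benzene | C#CC(C)(C)Oc1ccc(Br)cc1 | intermediate
12 | 6-bromo-2,2-dimethyl-2H-chromene | CC1(C)C=Cc2cc(Br)ccc2O1 | intermediate
13 | (3R,4R)-6-bromo-3,4-epoxy-2,2-dimethylchromane | CC1(C)Oc2ccc(Br)cc2[C@H]2O[C@@H]12 | intermediate
14 | (3R)-6-bromo-2,2-dimethylchroman-3-ol | CC1(C)Oc2ccc(Br)cc2C[C@H]1O | intermediate
15 | (3R)-3-(benzyloxy)-6-bromo-2,2-dimethylchromane | CC1(C)Oc2ccc(Br)cc2C[C@H]1OCc1ccccc1 | intermediate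
16 | propiolic acid (prop-2-ynoic acid) | C#CC(=O)O | starting material
17 | 3-[(3R)-3-(benzyloxy)-2,2-dimethylchroman-6-yl]prop-2-ynoic acid | CC1(C)Oc2ccc(C#CC(=O)O)cc2C[C@H]1OCc1ccccc1 | intermediate
18 | 3,5-bis(benzyloxy)benzyne (in flask) | C1(OCc2ccccc2)=CC(OCc2ccccc2)=CC#C1 | intermediate
19 | 1-[2,4-bis(benzyloxy)-6-hydroxyphenyl]-3-[(3R)-3-(benzyloxy)-2,2-dimethylchroman-6-yl]prop-2-yn-1-one (in flask) | CC1(C)Oc2ccc(C#CC(=O)c3c(O)cc(OCc4ccccc4)cc3OCc3ccccc3)cc2C[C@H]1OCc1ccccc1 | intermediate
20 | 5,7-bis(benzyloxy)-2-[(3R)-3-(benzyloxy)-2,2-dimethylchroman-6-yl]-4H-chromen-4-one | CC1(C)Oc2ccc(-c3cc(=O)c4c(OCc5ccccc5)cc(OCc5ccccc5)cc4o3)cc2C[C@H]1OCc1ccccc1 | intermediate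
21 | 3-lithio derivative of 20 (in flask) | CC1(C)Oc2ccc(-c3oc4cc(OCc5ccccc5)cc(OCc5ccccc5)c4c(=O)c3[Li])cc2C[C@H]1OCc1ccccc1 | intermediate
22 | dimethyl {5,7-bis(benzyloxy)-2-[(3R)-3-(benzyloxy)-2,2-dimethylchroman-6-yl]-4-oxo-4H-chromen-3-yl}boronate (in flask) | CC1(C)Oc2ccc(-c3oc4cc(OCc5ccccc5)cc(OCc5ccccc5)c4c(=O)c3B(OC)OC)cc2C[C@H]1OCc1ccccc1 | intermediate
23 | 5,7-bis(benzyloxy)-2-[(3R)-3-(benzyloxy)-2,2-dimethylchroman-6-yl]-3-hydroxy-4H-chromen-4-one | CC1(C)Oc2ccc(-c3oc4cc(OCc5ccccc5)cc(OCc5ccccc5)c4c(=O)c3O)cc2C[C@H]1OCc1ccccc1 | intermediate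
24 | 3,5,7-trihydroxy-2-[(3R)-3-hydroxy-2,2-dimethylchroman-6-yl]-4H-chromen-4-one | CC1(C)Oc2ccc(-c3oc4cc(O)cc(O)c4c(=O)c3O)cc2C[C@H]1O | target

**Step count**
Total: 12 steps. Longest linear sequence: 9 steps (steps 4–12, from 4-bromophenol); the aryne branch (steps 1–3) joins at step 10.

**Steps most likely to fail**

Step 10. The aryl anion may be protonated before it transfers the acyl group, which stops the sequence at simple O-arylation. The alkynoic acid may also decarboxylate under fluoride at 125 °C, or the phenoxide may close 5-exo instead of 6-endo. The fallback gives up the aryne and builds ring C by a Baker–Venkataraman sequence. It sets out from bromide 15. Bromine–lithium exchange (n-BuLi, THF, −78 °C) gives (3R)-3-(benzyloxy)-6-lithio-2,2-dimethylchromane F1, which is trapped with CO2 and acidified to (3R)-3-(benzyloxy)-2,2-dimethylchromane-6-carboxylic acid F2. Esterification with purchased 1-[2,4-bis(benzyloxy)-6-hydroxyphenyl]ethan-1-one (EDC·HCl, DMAP, CH2Cl2) should give 2-acetyl-3,5-bis(benzyloxy)phenyl (3R)-3-(benzyloxy)-2,2-dimethylchromane-6-carboxylate F3. Base-induced acyl migration (KOH, pyridine, 50 °C) should then give 1-[2,4-bis(benzyloxy)-6-hydroxyphenyl]-3-[(3R)-3-(benzyloxy)-2,2-dimethylchroman-6-yl]propane-1,3-dione F4, and cyclodehydration (p-TsOH, toluene, 80 °C) returns to the route at flavone 20.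

Step 11. Deprotonation at C3 may be incomplete beside the bulky 5-benzyloxy group, the amide base may add to C2 of the chromone, or the boronate may be lost by protodeboronation before oxidation. The fallback oxidises the C2=C3 bond directly. It sets out from flavone 20, which is epoxidised with dimethyldioxirane (acetone/CH2Cl2, 0 °C, monitored so that benzylic oxidation of the ethers does not set in) to 5,7-bis(benzyloxy)-2-[(3R)-3-(benzyloxy)-2,2-dimethylchroman-6-yl]-2,3-epoxy-2,3-dihydro-4H-chromen-4-one F5, formed as a mixture of epoxide diastereomers. Acid-catalysed opening and tautomerisation (p-TsOH cat., CH2Cl2) converts both diastereomers into the same flavonol and returns to the route at 23.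

Step 9. Oxidative addition of the electron-rich aryl bromide to zerovalent palladium may be slow, so that decarboxylation of propiolic acid or of the product, and decarboxylative double coupling, take over. The fallback installs the alkyne and the carboxyl group separately. It sets out from bromide 15, which is coupled with ethynyltrimethylsilane (PdCl2(PPh3)2, CuI, Et3N, 70 °C) to {[(3R)-3-(benzyloxy)-2,2-dimethylchroman-6-yl]ethynyl}trimethylsilane F6. Desilylation (K2CO3, MeOH) gives (3R)-3-(benzyloxy)-6-ethynyl-2,2-dimethylchromane F7. Deprotonation (n-BuLi, THF, −78 °C) gives the lithium acetylide of F7, lithium [(3R)-3-(benzyloxy)-2,2-dimethylchroman-6-yl]acetylide F8, and trapping with CO2 followed by acidification returns to the route at acid 17.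

**Further compounds**
F1 | step 10 | (3R)-3-(benzyloxy)-6-lithio-2,2-dimethylchromane | CC1(C)Oc2ccc([Li])cc2C[C@H]1OCc1ccccc1
F2 | step 10 | (3R)-3-(benzyloxy)-2,2-dimethylchromane-6-carboxylic acid | CC1(C)Oc2ccc(C(=O)O)cc2C[C@H]1OCc1ccccc1
F3 | step 10 | 2-acetyl-3,5-bis(benzyloxy)phenyl (3R)-3-(benzyloxy)-2,2-dimethylchromane-6-carboxylate | CC1(C)Oc2ccc(C(=O)Oc3cc(OCc4ccccc4)cc(OCc4ccccc4)c3C(C)=O)cc2C[C@H]1OCc1ccccc1
F4 | step 10 | 1-[2,4-bis(benzyloxy)-6-hydroxyphenyl]-3-[(3R)-3-(benzyloxy)-2,2-dimethylchroman-6-yl]propane-1,3-dione | CC1(C)Oc2ccc(C(=O)CC(=O)c3c(O)cc(OCc4ccccc4)cc3OCc3ccccc3)cc2C[C@H]1OCc1ccccc1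
F5 | step 11 | 5,7-bis(benzyloxy)-2-[(3R)-3-(benzyloxy)-2,2-dimethylchroman-6-yl]-2,3-epoxy-2,3-dihydro-4H-chromen-4-one (mixture of epoxide diastereomers) | CC1(C)Oc2ccc(C34OC3C(=O)c3c(OCc5ccccc5)cc(OCc5ccccc5)cc3O4)cc2C[C@H]1OCc1ccccc1
F6 | step 9 | {[(3R)-3-(benzyloxy)-2,2-dimethylchroman-6-yl]ethynyl}trimethylsilane | CC1(C)Oc2ccc(C#C[Si](C)(C)C)cc2C[C@H]1OCc1ccccc1
F7 | step 9 | (3R)-3-(benzyloxy)-6-ethynyl-2,2-dimethylchromane | CC1(C)Oc2ccc(C#C)cc2C[C@H]1OCc1ccccc1
F8 | step 9 | lithium [(3R)-3-(benzyloxy)-2,2-dimethylchroman-6-yl]acetylide | CC1(C)Oc2ccc(C#C[Li])cc2C[C@H]1OCc1ccccc1
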